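## The problem

The target is a depside: two fully or almost fully substituted benzene rings held together only by an aryl ester between the C1 carboxyl of ring A and O-4 of ring B. It has no stereocentre, so nothing has to be controlled in space; the task is one of regiochemistry and functional-group tolerance. Ring A (C1 ester carbonyl, C2 OMe, C3 CH2OH, C4 OMe, C5 H, C6 CH3) carries its carboxyl between a methoxy and a methyl group, so acylating a phenol with this acid is slow and needs forcing activation. Ring B is a 2,4-dihydroxy-3,6-dimethylbenzoic acid whose chelated O-2, free O-4 and carboxyl must be told apart. Three groups dislike rough treatment: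

- the aryl ester, which is open to hydroxide, alkoxide and amines;
- the salicylic acid of ring B, which decarboxylates when heated as the free acid;
- the ring A hydroxymethyl group, a benzylic alcohol between two methoxy groups, which ionises in acid and whose C–O bond is open to hydrogenolysis.

The feature that allows a way round the hindered acylation is the substitution pattern of ring A: C2–C3–C4–C5 is a 1,1,3-trioxygenated butadiene carrying the C3 carbon, and C6–C1 with its methyl and carboxyl is a but-2-ynoate. Ring A can therefore be grown onto an ester that already exists.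

## Retrosynthesis

**Unmasking (20 to 19 to 18).** The O–Si bond of a tert-butyldiphenylsilyl ether on the ring A hydroxymethyl group is cut first, then the two O–CH2Ph bonds on ring B. A benzyl ether on the hydroxymethyl oxygen would save a step. It would, however, put a doubly benzylic ether on palladium under hydrogen, and cleavage on the ring A side would leave a C3 methyl group for good. The silyl ether leaves only unambiguous benzyl groups for hydrogenolysis and comes off last under buffered fluoride. The forward steps must spare the ArCH2–OSi bond during hydrogenolysis and the aryl ester during desilylation.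

**O-Methylation (18 to 17).** The O–CH3 bond at ring A C2 is cut. The cycloaddition below delivers O-2 as a chelated phenol, because a silyl ketene acetal is the practical form of the diene. Methylating it afterwards requires that the equally chelated O-2 of ring B already be capped, which is why ring B carries a benzyl ether there.

**Key disconnection (17 to 7 + 14).** The C1–C2 and C5–C6 bonds of ring A are cut, taking the whole ring apart into diene 14 and the aryl but-2-ynoate 7. The neighbouring cut, the ester C–O bond, leads back to a 2,6-disubstituted benzoic acid and a hindered acylation. A cut at C3–CH2 would require a late hydroxymethylation choosing C3 over C5. The chosen cut removes one ring and leaves an ester that is easy to make. The forward reaction must be regioselective (CH3 to C6, oxygens to C2 and C4) and must tolerate the benzyl ester, the benzyl ether and the silyl ether.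

**Butynoate ester (7 to 5 + 6).** The ester C–O bond is cut to phenol 5 and but-2-ynoic acid 6. This is the same bond that is hard to form in the classical approach, but here the acid is small and linear and the phenol has a free ortho position.

**Ring B protection (5 back to 1).** Only O–C bonds of protecting groups are cut, back to commercial ester 1 through 4, 3 and 2. The free O-4 is the more reactive phenol, so it must be masked with an allyl group while the acid and the chelated O-2 are benzylated. Hydrolysing the methyl ester before benzylation lets one step install both benzyl groups.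

**Diene (14 to 13 to 11).** The O–Si bond of the ketene acetal is cut to enoate 13, and the enol ether O–CH3 bond to β-keto ester 11, through ketal 12. This is the standard preparation of 1,3-dimethoxy-1-silyloxy dienes. The silyl ether must be bulky enough to survive the acid used for enol ether formation.

**Keto ester (11 to 9 + 10, 9 to 8).** The C2–C3 bond of 11 is cut to the enolate of silyloxy ester 9 and Weinreb amide 10; 9 comes from methyl 3-hydroxypropanoate 8. The alternative cut at C2–CH2O, alkylation of an acetoacetate enolate with a chloromethyl ether, is rejected because such hard electrophiles go mainly to the enolate oxygen.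

## Roads not taken

**Alternative 1:** aryne route to the ring A acid.
- Cut: the depside ester C–O bond, then C6–CH3 and C1–COOH of ring A.
- Forward key step: the symmetrical bromide A2 is deprotonated between bromine and methoxy by lithium 2,2,6,6-tetramethylpiperidide and loses LiBr to give aryne A3. MeMgBr adds at C6, distal to the C2 methoxy group, and CO2 carboxylates C1 to give acid A1.
- Merits: both ring hydrogens of A2 are equivalent, so only one aryne can form, and the methoxy group directs the addition. Ring A arrives with both methyl ethers in place. Ring B then needs only a benzyl ester, since its chelated O-2 need not be capped when no late O-methylation follows. The whole route would be several steps shorter than the chosen one.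
- Weak points: three components must combine in the right order while the amide base can also add to A3. A1 is exactly the 2,6-disubstituted acid whose esterification with a phenol such as 5 is hard; the strong electrophilic activation it needs (oxalyl chloride or trifluoroacetic anhydride) threatens the 2,6-dimethoxybenzyl silyl ether.
- Comparison: this road is better in step count and convergence. The chosen plan sets against that an ester bond formed from an unhindered acid and no step in which a labile benzylic ether meets a strong acylating medium.

**Alternative 2:** biomimetic aromatisation to ring B.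
- Cut: the C1–C6 bond of ring B.
- Forward key step: with Et3N, C5 of the dioxinone in diketo-dioxinone A5 adds to the terminal methyl ketone and water is lost, giving benzodioxinone A4.
- Merits: the conditions are mild. A4 has O-4 free while O-2 and the carboxyl are masked together, a differentiation that costs the chosen plan four steps (1 to 5).
- Weak points: the step builds ring B, the part that can be bought as 1, and A5 itself needs several steps. Ring A and the hindered ester remain unsolved. Opening the dioxinone at the end needs hydroxide or alkoxide, which would also attack the depside ester; opening it before acylation only leads back to a benzyl ester of the type 5.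
- Comparison: it is better only in how it differentiates ring B. The chosen plan is longer in protecting-group steps on ring B but spends its key step on the real difficulty.

**Alternative 3:** pyrone cycloaddition to ring A.
- Cut: C2–C3 and C4–C5 of ring A.
- Forward key step: pyrone A7 and ynol ether A8 undergo (4+2) cycloaddition and lose CO2, giving benzoate A6 with all six substituents.
- Merits: both methyl ethers are present from the start and CO2 is the only by-product. Polarity matching fixes the orientation, the nucleophilic alkyne carbon joining the acetal-type C6 of A7. No late O-methylation is needed, so ring B could again go without its 2-O-benzyl group.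
- Weak points: A7 is not a catalogue compound. A8 is prone to hydration and polymerisation at the temperatures pyrone cycloadditions need. A6 is a methyl ester of a doubly ortho-substituted acid, so forcing hydrolysis and then the hindered esterification still lie ahead, both with a silyl ether on board.
- Comparison: it is close in spirit to the chosen plan and delivers a more finished ring A. The chosen plan answers that its cycloaddition also settles the ester bond.

Key step: step 10

Assumption: the double-bond geometry of enoate 13 and of ketene acetal 14 is left undefined because it is erased when ring A aromatises; compounds 11, 12 and 15 are racemic and lose their stereocentres on the way.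

## Route

Step 1
Reactants: 1 methyl 2,4-dihydroxy-3,6-dimethylbenzoate
Product: 2 methyl 4-(allyloxy)-2-hydroxy-3,6-dimethylbenzoate
Conditions: allyl bromide (1.1 equiv), K2CO3, acetone, reflux
Reagents that add atoms: allyl bromide, C=CCBr
Why: Williamson ether synthesis; O-4 is the more acidic, unchelated phenol, while O-2 is hydrogen-bonded to the ester carbonyl and flanked by the C3 methyl group, so one equivalent of halide should alkylate O-4 only.

Step 2
Reactants: 2 methyl 4-(allyloxy)-2-hydroxy-3,6-dimethylbenzoate
Product: 3 4-(allyloxy)-2-hydroxy-3,6-dimethylbenzoic acid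
Conditions: KOH, DMSO/H2O, 80 °C; then cold 1 M HCl to pH 2
Reagents that add atoms: potassium hydroxide, [K+].[OH-]
Why: Saponification of a di-ortho-substituted benzoate; hot hydroxide in aqueous DMSO is the usual answer to such hindered esters, the dianion is stable to heat, and the acid is set free cold so that it does not decarboxylate.

Step 3
Reactants: 3 4-(allyloxy)-2-hydroxy-3,6-dimethylbenzoic acid
Product: 4 benzyl 4-(allyloxy)-2-(benzyloxy)-3,6-dimethylbenzoate
Conditions: BnBr (2.5 equiv), K2CO3, DMF, 60 °C
Reagents that add atoms: benzyl bromide, BrCc1ccccc1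
Why: Double O-alkylation; the carboxylate is benzylated first and the chelated phenoxide follows in warm DMF, which is standard in depside work.

Step 4
Reactants: 4 benzyl 4-(allyloxy)-2-(benzyloxy)-3,6-dimethylbenzoate
Product: 5 benzyl 2-(benzyloxy)-4-hydroxy-3,6-dimethylbenzoate
Conditions: Pd(PPh3)4 (cat.), morpholine, THF, rt
Reagents that add atoms: none
Why: Tsuji–Trost deallylation; zerovalent palladium ionises the aryl allyl ether to a π-allyl complex that morpholine captures, and benzyl ester and benzyl ether are not touched.

Step 5
Reactants: 5 benzyl 2-(benzyloxy)-4-hydroxy-3,6-dimethylbenzoate; 6 but-2-ynoic acid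
Product: 7 benzyl 2-(benzyloxy)-4-(but-2-ynoyloxy)-3,6-dimethylbenzoate
Conditions: DCC, DMAP (cat.), CH2Cl2, 0 °C to rt
Reagents that add atoms: none
Why: Steglich esterification; the acid is small and linear and the phenol has one free ortho position, so acylation is unhindered, and low temperature with little DMAP limits amine addition to the triple bond.

Step 6
Reactants: 8 methyl 3-hydroxypropanoate
Product: 9 methyl 3-[(tert-butyldiphenylsilyl)oxy]propanoate
Conditions: TBDPSCl, imidazole, DMF, rt
Reagents that add atoms: tert-butyl(chloro)diphenylsilane, CC(C)(C)[Si](Cl)(c1ccccc1)c1ccccc1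
Why: Routine silylation of a primary alcohol; the diphenyl-tert-butylsilyl group is chosen for its resistance to the acid of step 8 and step 10.

Step 7
Reactants: 9 methyl 3-[(tert-butyldiphenylsilyl)oxy]propanoate; 10 N-methoxy-N-methylacetamide
Product: 11 methyl 2-{[(tert-butyldiphenylsilyl)oxy]methyl}-3-oxobutanoate (racemic)
Conditions: LiN(iPr)2, THF, −78 °C; then 10, −78 to −20 °C; aq. NH4Cl
Reagents that add atoms: none
Why: Crossed Claisen acylation of an ester enolate by a Weinreb amide; the chelated tetrahedral adduct lasts until the quench, so the acidic keto ester never meets the enolate, and the low temperature holds back β-elimination of silanolate.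

Step 8
Reactants: 11 methyl 2-{[(tert-butyldiphenylsilyl)oxy]methyl}-3-oxobutanoate
Product: 13 methyl 2-{[(tert-butyldiphenylsilyl)oxy]methyl}-3-methoxybut-2-enoate, via dimethyl ketal 12 (not isolated)
Conditions: HC(OMe)3, camphorsulfonic acid (cat.), MeOH, rt; then PhMe, reflux with removal of MeOH
Reagents that add atoms: trimethyl orthoformate, COC(OC)OC; methanol, CO
Why: Acid-catalysed ketalisation with the orthoester as water scavenger, then thermal loss of methanol to the conjugated enol ether, as used for 2-alkyl acetoacetates; a deconjugated isomer, should some form, gives the same dienolate in step 9.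

Step 9
Reactants: 13 methyl 2-{[(tert-butyldiphenylsilyl)oxy]methyl}-3-methoxybut-2-enoate
Product: 14 2-{[(tert-butyldiphenylsilyl)oxy]methyl}-1,3-dimethoxy-1-[(trimethylsilyl)oxy]buta-1,3-diene
Conditions: LiN(iPr)2, THF, −78 °C; TMSCl, −78 °C to rt; pentane, filtration under argon, used crude
Reagents that add atoms: chlorotrimethylsilane, C[Si](C)(C)Cl
Why: Vinylogous (γ) deprotonation of a β-methoxy enoate and O-silylation of the dienolate, the standard entry to Brassard-type dienes; the C4 methyl is the only acidic site, and the cold silyl chloride quench outruns loss of silanolate.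

Step 10
Reactants: 7 benzyl 2-(benzyloxy)-4-(but-2-ynoyloxy)-3,6-dimethylbenzoate; 14 2-{[(tert-butyldiphenylsilyl)oxy]methyl}-1,3-dimethoxy-1-[(trimethylsilyl)oxy]buta-1,3-diene
Product: 17 benzyl 2-(benzyloxy)-4-[(3-{[(tert-butyldiphenylsilyl)oxy]methyl}-2-hydroxy-4-methoxy-6-methylbenzoyl)oxy]-3,6-dimethylbenzoate, via cyclohexa-1,4-diene cycloadduct 15 (not isolated), via ring A trimethylsilyl ether 16 (not isolated)
Conditions: 14 (2.5 equiv), PhMe, 120 °C, sealed tube; then 1 M HCl, THF, 0 °C to rt
Reagents that add atoms: none
Why: Normal-electron-demand Diels–Alder reaction of an electron-rich vinylketene acetal with an acetylenic ester, the closest known type being Brassard-type 1-alkoxy-1-silyloxy diene cycloadditions with alkynoates that give salicylates and resorcylates after aromatisation. The largest HOMO coefficient of 14 lies on its unsubstituted CH2 terminus and the largest LUMO coefficient of 7 on the methyl-bearing β-carbon, so C5–C6 forms first and C1–C2 follows, either in one asynchronous step or as Michael addition followed by attack of the allenolate α-carbon on the silyloxycarbenium carbon. Ring A is thus closed in the (4+2) mode, which in the stepwise limit is a 6-(enolendo)-exo-trig closure. Adduct 15 is a 1,4-cyclohexadiene whose ketal carbon and ring CH2 stand para to each other, so 1,4-loss of methanol gives silyl ether 16 and dilute acid frees the chelated phenol of 17. No stereocentre survives: the ketal carbon of 15 forms racemic and is flattened on aromatisation. The selectivity needed is regiochemical and the polarity match secures it, placing CH3 at C6 and the oxygens at C2 and C4, whereas the reverse orientation would join the two electron-poor carbons. The aryl ester makes the ynoate more electron-poor than an alkyl but-2-ynoate, which offsets the retarding β-methyl group, and the benzyl ester and ethers of ring B are inert to a neutral silyl ketene acetal. Any adduct that loses silanol instead of methanol gives the 2-methyl ether, which is compound 18 and rejoins the route after step 11.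

Step 11
Reactants: 17 benzyl 2-(benzyloxy)-4-[(3-{[(tert-butyldiphenylsilyl)oxy]methyl}-2-hydroxy-4-methoxy-6-methylbenzoyl)oxy]-3,6-dimethylbenzoate
Product: 18 benzyl 2-(benzyloxy)-4-[(3-{[(tert-butyldiphenylsilyl)oxy]methyl}-2,4-dimethoxy-6-methylbenzoyl)oxy]-3,6-dimethylbenzoate
Conditions: MeI, K2CO3, DMF, rt to 40 °C
Reagents that add atoms: iodomethane, CI
Why: Williamson methylation of a chelated salicylate phenol; ring B has no free hydroxyl, the aryl ester is stable to carbonate in dry DMF, and the bulky silyl group should not migrate to the more stable phenoxide.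

Step 12
Reactants: 18 benzyl 2-(benzyloxy)-4-[(3-{[(tert-butyldiphenylsilyl)oxy]methyl}-2,4-dimethoxy-6-methylbenzoyl)oxy]-3,6-dimethylbenzoate
Product: 19 4-[(3-{[(tert-butyldiphenylsilyl)oxy]methyl}-2,4-dimethoxy-6-methylbenzoyl)oxy]-2-hydroxy-3,6-dimethylbenzoic acid
Conditions: H2 (1 atm), 10% Pd/C, EtOAc, rt
Reagents that add atoms: none
Why: Catalytic hydrogenolysis; the benzyl ester and the aryl benzyl ether cleave fast in neutral ethyl acetate, while the ring A benzylic carbon carries a bulky silyl ether between two methoxy groups, which should keep its C–O bond off the catalyst.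

Step 13
Reactants: 19 4-[(3-{[(tert-butyldiphenylsilyl)oxy]methyl}-2,4-dimethoxy-6-methylbenzoyl)oxy]-2-hydroxy-3,6-dimethylbenzoic acid
Product: 20 2-hydroxy-4-{[3-(hydroxymethyl)-2,4-dimethoxy-6-methylbenzoyl]oxy}-3,6-dimethylbenzoic acid
Conditions: HF·pyridine, pyridine, THF, 0 °C to rt
Reagents that add atoms: none
Why: Fluoride-induced Si–O cleavage of a primary silyl ether; the pyridine-buffered reagent should be neither basic enough to open the hindered aryl ester nor acidic enough to ionise the benzylic alcohol.

## Compound list

1 | methyl 2,4-dihydroxy-3,6-dimethylbenzoate | COC(=O)c1c(C)cc(O)c(C)c1O | starting material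
2 | methyl 4-(allyloxy)-2-hydroxy-3,6-dimethylbenzoate | COC(=O)c1c(C)cc(OCC=C)c(C)c1O | intermediate
3 | 4-(allyloxy)-2-hydroxy-3,6-dimethylbenzoic acid | OC(=O)c1c(C)cc(OCC=C)c(C)c1O | intermediate
4 | benzyl 4-(allyloxy)-2-(benzyloxy)-3,6-dimethylbenzoate | C=CCOc1cc(C)c(C(=O)OCc2ccccc2)c(OCc2ccccc2)c1C | intermediate
5 | benzyl 2-(benzyloxy)-4-hydroxy-3,6-dimethylbenzoate | Cc1cc(O)c(C)c(OCc2ccccc2)c1C(=O)OCc1ccccc1 | intermediate
6 | but-2-ynoic acid | CC#CC(=O)O | starting material
7 | benzyl 2-(benzyloxy)-4-(but-2-ynoyloxy)-3,6-dimethylbenzoate | CC#CC(=O)Oc1cc(C)c(C(=O)OCc2ccccc2)c(OCc2ccccc2)c1C | intermediate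
8 | methyl 3-hydroxypropanoate | COC(=O)CCO | starting material
9 | methyl 3-[(tert-butyldiphenylsilyl)oxy]propanoate | COC(=O)CCO[Si](c1ccccc1)(c1ccccc1)C(C)(C)C | intermediate
10 | N-methoxy-N-methylacetamide | CC(=O)N(C)OC | starting material
11 | methyl 2-{[(tert-butyldiphenylsilyl)oxy]methyl}-3-oxobutanoate (racemic) | COC(=O)C(CO[Si](c1ccccc1)(c1ccccc1)C(C)(C)C)C(C)=O | intermediate
12 | methyl 2-{[(tert-butyldiphenylsilyl)oxy]methyl}-3,3-dimethoxybutanoate (racemic) | COC(=O)C(CO[Si](c1ccccc1)(c1ccccc1)C(C)(C)C)C(C)(OC)OC | intermediate
13 | methyl 2-{[(tert-butyldiphenylsilyl)oxy]methyl}-3-methoxybut-2-enoate (geometry undefined) | COC(=O)C(CO[Si](c1ccccc1)(c1ccccc1)C(C)(C)C)=C(C)OC | intermediate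
14 | 2-{[(tert-butyldiphenylsilyl)oxy]methyl}-1,3-dimethoxy-1-[(trimethylsilyl)oxy]buta-1,3-diene (geometry undefined) | C=C(OC)C(CO[Si](c1ccccc1)(c1ccccc1)C(C)(C)C)=C(OC)O[Si](C)(C)C | intermediate
15 | benzyl 2-(benzyloxy)-4-{[5-{[(tert-butyldiphenylsilyl)oxy]methyl}-4,6-dimethoxy-2-methyl-6-[(trimethylsilyl)oxy]cyclohexa-1,4-diene-1-carbonyl]oxy}-3,6-dimethylbenzoate (racemic) | COC1=C(CO[Si](c2ccccc2)(c2ccccc2)C(C)(C)C)C(OC)(O[Si](C)(C)C)C(C(=O)Oc2cc(C)c(C(=O)OCc3ccccc3)c(OCc3ccccc3)c2C)=C(C)C1 | intermediate
16 | benzyl 2-(benzyloxy)-4-[(3-{[(tert-butyldiphenylsilyl)oxy]methyl}-4-methoxy-6-methyl-2-[(trimethylsilyl)oxy]benzoyl)oxy]-3,6-dimethylbenzoate | COc1cc(C)c(C(=O)Oc2cc(C)c(C(=O)OCc3ccccc3)c(OCc3ccccc3)c2C)c(O[Si](C)(C)C)c1CO[Si](c1ccccc1)(c1ccccc1)C(C)(C)C | intermediate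
17 | benzyl 2-(benzyloxy)-4-[(3-{[(tert-butyldiphenylsilyl)oxy]methyl}-2-hydroxy-4-methoxy-6-methylbenzoyl)oxy]-3,6-dimethylbenzoate | COc1cc(C)c(C(=O)Oc2cc(C)c(C(=O)OCc3ccccc3)c(OCc3ccccc3)c2C)c(O)c1CO[Si](c1ccccc1)(c1ccccc1)C(C)(C)C | intermediate
18 | benzyl 2-(benzyloxy)-4-[(3-{[(tert-butyldiphenylsilyl)oxy]methyl}-2,4-dimethoxy-6-methylbenzoyl)oxy]-3,6-dimethylbenzoate | COc1cc(C)c(C(=O)Oc2cc(C)c(C(=O)OCc3ccccc3)c(OCc3ccccc3)c2C)c(OC)c1CO[Si](c1ccccc1)(c1ccccc1)C(C)(C)C | intermediate
19 | 4-[(3-{[(tert-butyldiphenylsilyl)oxy]methyl}-2,4-dimethoxy-6-methylbenzoyl)oxy]-2-hydroxy-3,6-dimethylbenzoic acid | COc1cc(C)c(C(=O)Oc2cc(C)c(C(=O)O)c(O)c2C)c(OC)c1CO[Si](c1ccccc1)(c1ccccc1)C(C)(C)C | intermediate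
20 | 2-hydroxy-4-{[3-(hydroxymethyl)-2,4-dimethoxy-6-methylbenzoyl]oxy}-3,6-dimethylbenzoic acid | COc1cc(C)c(C(=O)Oc2cc(C)c(C(=O)O)c(O)c2C)c(OC)c1CO | target

## Step count and risks

Total: 13 steps. Longest linear sequence: 9 steps (steps 1–5 and 10–13, from 1). The diene branch (steps 6–9) joins at step 10.

**Step 10 (key step).** The likeliest failure is thermal decay of the silyl ketene acetal (protodesilylation, silyl shift to carbon, oligomerisation) outrunning a slow cycloaddition. Both the β-methyl group of the ynoate and the substituent at C2 of the diene retard bond formation. The fallback uses a more reactive surrogate of the but-2-ynoate that forms the same two ring bonds; it sets out from 5 and returns at 17. Phenol 5 would be esterified with but-3-ynoic acid (DCC, CH2Cl2, 0 °C) to benzyl 2-(benzyloxy)-4-(but-3-ynoyloxy)-3,6-dimethylbenzoate F1. A catalytic amount of Et3N would isomerise this to the allenic ester benzyl 2-(benzyloxy)-4-(buta-2,3-dienoyloxy)-3,6-dimethylbenzoate F2. Allenic esters are established, more reactive stand-ins for but-2-ynoates towards oxygenated dienes. Diene 14 should add across the α,β double bond of F2 well below 100 °C in the same orientation, giving the 6-methylidenecyclohexene adduct F3. Dilute acid should then remove methanol and the silyl group while the exocyclic double bond moves into the ring, which gives 17.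

**Step 8.** Loss of methanol from ketal 12 may stop short, or the acid may strip the silyloxy group, whose CH2–O bond becomes allylic to an enol ether in 13. The fallback drops the enol methyl ether and uses a bis(silyloxy) diene instead; it sets out from 11 and returns at 18. Keto ester 11 with TMSCl and Et3N would give methyl 2-{[(tert-butyldiphenylsilyl)oxy]methyl}-3-[(trimethylsilyl)oxy]but-2-enoate F7. LiN(iPr)2 and TMSCl at −78 °C would convert it into the Chan-type diene 2-{[(tert-butyldiphenylsilyl)oxy]methyl}-1-methoxy-1,3-bis[(trimethylsilyl)oxy]buta-1,3-diene F8. Cycloaddition with 7 as in step 10 would give the bis(silyloxy) cyclohexadiene adduct F9, and acid would turn it into the ring A 2,4-dihydroxy depside F10. Excess MeI with K2CO3 in DMF would methylate both ring A phenols at once and give 18.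

**Step 7.** The ester enolate may expel silanolate (E1cB) before it is acylated, or the Weinreb amide may be deprotonated instead of attacked. The fallback replaces acylation by aldol addition and oxidation; it sets out from 9 and returns at 11. The lithium enolate of 9 would be added to acetaldehyde at −78 °C, where aldol addition is much faster than elimination, giving methyl 2-{[(tert-butyldiphenylsilyl)oxy]methyl}-3-hydroxybutanoate F6 as a mixture of diastereomers. Dess–Martin periodinane in CH2Cl2 would oxidise F6 to 11.

**Step 2.** Hydrolysis may stall because the ortho phenoxide deactivates a carbonyl that the C6 methyl already shields, and the electron-rich salicylic acid may decarboxylate on acidification. The fallback caps the phenol before the ester is hydrolysed; it sets out from 2 and returns at 4, one step longer. Ester 2 would be benzylated (BnBr, K2CO3, DMF, 60 °C) to methyl 4-(allyloxy)-2-(benzyloxy)-3,6-dimethylbenzoate F4. Hydrolysis (KOH, DMSO/H2O, 100 °C) would give 4-(allyloxy)-2-(benzyloxy)-3,6-dimethylbenzoic acid F5, which has no free ortho hydroxyl and therefore no easy decarboxylation path. Benzylation of the carboxylate (BnBr, K2CO3, DMF) would give 4.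

## Further compounds

F1 | step 10 | benzyl 2-(benzyloxy)-4-(but-3-ynoyloxy)-3,6-dimethylbenzoate | C#CCC(=O)Oc1cc(C)c(C(=O)OCc2ccccc2)c(OCc2ccccc2)c1C
F2 | step 10 | benzyl 2-(benzyloxy)-4-(buta-2,3-dienoyloxy)-3,6-dimethylbenzoate | C=C=CC(=O)Oc1cc(C)c(C(=O)OCc2ccccc2)c(OCc2ccccc2)c1C
F3 | step 10 | benzyl 2-(benzyloxy)-4-{[3-{[(tert-butyldiphenylsilyl)oxy]methyl}-2,4-dimethoxy-6-methylidene-2-[(trimethylsilyl)oxy]cyclohex-3-ene-1-carbonyl]oxy}-3,6-dimethylbenzoate (mixture of racemic diastereomers) | COC1=C(CO[Si](c2ccccc2)(c2ccccc2)C(C)(C)C)C(OC)(O[Si](C)(C)C)C(C(=O)Oc2cc(C)c(C(=O)OCc3ccccc3)c(OCc3ccccc3)c2C)C(=C)C1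
F4 | step 2 | methyl 4-(allyloxy)-2-(benzyloxy)-3,6-dimethylbenzoate | COC(=O)c1c(C)cc(OCC=C)c(C)c1OCc1ccccc1
F5 | step 2 | 4-(allyloxy)-2-(benzyloxy)-3,6-dimethylbenzoic acid | OC(=O)c1c(C)cc(OCC=C)c(C)c1OCc1ccccc1
F6 | step 7 | methyl 2-{[(tert-butyldiphenylsilyl)oxy]methyl}-3-hydroxybutanoate (mixture of racemic diastereomers) | COC(=O)C(CO[Si](c1ccccc1)(c1ccccc1)C(C)(C)C)C(C)O
F7 | step 8 | methyl 2-{[(tert-butyldiphenylsilyl)oxy]methyl}-3-[(trimethylsilyl)oxy]but-2-enoate | COC(=O)C(CO[Si](c1ccccc1)(c1ccccc1)C(C)(C)C)=C(C)O[Si](C)(C)C
F8 | step 8 | 2-{[(tert-butyldiphenylsilyl)oxy]methyl}-1-methoxy-1,3-bis[(trimethylsilyl)oxy]buta-1,3-diene | C=C(O[Si](C)(C)C)C(CO[Si](c1ccccc1)(c1ccccc1)C(C)(C)C)=C(OC)O[Si](C)(C)C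
F9 | step 8 | benzyl 2-(benzyloxy)-4-{[5-{[(tert-butyldiphenylsilyl)oxy]methyl}-6-methoxy-2-methyl-4,6-bis[(trimethylsilyl)oxy]cyclohexa-1,4-diene-1-carbonyl]oxy}-3,6-dimethylbenzoate (racemic) | C[Si](C)(C)OC1=C(CO[Si](c2ccccc2)(c2ccccc2)C(C)(C)C)C(OC)(O[Si](C)(C)C)C(C(=O)Oc2cc(C)c(C(=O)OCc3ccccc3)c(OCc3ccccc3)c2C)=C(C)C1
F10 | step 8 | benzyl 2-(benzyloxy)-4-[(3-{[(tert-butyldiphenylsilyl)oxy]methyl}-2,4-dihydroxy-6-methylbenzoyl)oxy]-3,6-dimethylbenzoate | Cc1cc(O)c(CO[Si](c2ccccc2)(c2ccccc2)C(C)(C)C)c(O)c1C(=O)Oc1cc(C)c(C(=O)OCc2ccccc2)c(OCc2ccccc2)c1C
A1 | alternative 1 | 2,4-dimethoxy-6-methyl-3-{[(triisopropylsilyl)oxy]methyl}benzoic acid | COc1cc(C)c(C(=O)O)c(OC)c1CO[Si](C(C)C)(C(C)C)C(C)C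
A2 | alternative 1 | [(4-bromo-2,6-dimethoxybenzyl)oxy]triisopropylsilane | COc1cc(Br)cc(OC)c1CO[Si](C(C)C)(C(C)C)C(C)C
A3 | alternative 1 | 1,2-didehydro-3,5-dimethoxy-4-{[(triisopropylsilyl)oxy]methyl}benzene | COC1=C(CO[Si](C(C)C)(C(C)C)C(C)C)C(OC)=CC#C1
A4 | alternative 2 | 7-hydroxy-2,2,5,8-tetramethyl-4H-benzo[d][1,3]dioxin-4-one | Cc1cc(O)c(C)c2OC(C)(C)OC(=O)c12
A5 | alternative 2 | 6-(3,5-dioxohexan-2-yl)-2,2-dimethyl-4H-1,3-dioxin-4-one (racemic) | CC(=O)CC(=O)C(C)C1=CC(=O)OC(C)(C)O1
A6 | alternative 3 | methyl 3-{[(tert-butyldimethylsilyl)oxy]methyl}-2,4-dimethoxy-6-methylbenzoate | COC(=O)c1c(C)cc(OC)c(CO[Si](C)(C)C(C)(C)C)c1OC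
A7 | alternative 3 | methyl 6-methoxy-4-methyl-2-oxo-2H-pyran-5-carboxylate | COC(=O)C1=C(OC)OC(=O)C=C1C
A8 | alternative 3 | tert-butyl[(3-methoxyprop-2-yn-1-yl)oxy]dimethylsilane | COC#CCO[Si](C)(C)C(C)(C)C
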